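# Proposed synthesis of gnetucleistol F through an oxidative para-quinone methide ring closure

## Structural features

Gnetucleistol F is a stilbenoid built on a 2,3-dihydrobenzofuran: benzo ring A is fused to dihydrofuran ring B, C2 carries a 4-hydroxy-3,5-dimethoxyphenyl group (ring C), C3 a hydroxymethyl group, C7 a methoxy group, and C5 is joined through an (E)-ethene bridge to a 3,5-dihydroxyphenyl ring (ring D). The only stereocentres, C2 (R) and C3 (S), are neighbours on ring B and hold the aryl and hydroxymethyl groups trans. Three rings carry free phenols that are easily oxidised, the stilbene can isomerise in light, and the C2–O1 bond is a 4-hydroxybenzylic aryl ether that can open to a para-quinone methide under base or strong acid once the ring C phenol is free. The real difficulty is to fix the absolute configuration of C3, which carries only carbon substituents, to set C2 trans to it, and to keep three phenolic rings apart while one of them is manipulated. Ring A has its oxygen at C7a flanked by the C7 methoxy group and the C3a–C3 bond, which points to an ortho-Claisen origin for the C3 carbon. The key step exploits the fact that C2 is the benzylic carbon para to the hydroxyl of ring C and lies five atoms from the phenolic oxygen on C7a (O, C7a, C3a, C3, C2): two-electron oxidation of ring C turns C2 into the electrophilic end of a para-quinone methide within reach of that oxygen.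

## Logic of the disconnections

**23 to 22.** The four O–Si bonds are cut last. Every hydroxyl of 23 is then masked by one kind of group, so that hydride, MnO2 and the phosphonate anion never meet a free phenol. The forward step needs a fluoride source that is buffered, because a free ring C phenoxide could reopen ring B.

**22 to 17 and 21.** The C=C bond of the stilbene is cut. This is the most convergent cut available: it separates ring D from the chiral core and leaves a non-enolisable aryl aldehyde and a benzylic phosphonate. The forward olefination must give the E isomer and tolerate four silyl ethers.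

**21 to 20, 19 and 18.** The C–P bond, then the benzylic C–Br bond, then three O–Si bonds are cut. All three hydroxyls of 18 can be silylated without selectivity, and the benzylic silyl ether is exchanged for bromide directly. The forward bromination must spare the two aryl silyl ethers.

**17 to 16, 15 and 14.** No skeletal bond is cut. The C5 carbon goes back from aldehyde through the benzylic alcohol to the ester, and two O–Si bonds are removed. The ester is wanted in 14 because it is the deactivating group that ring A needs in the key step. Forward, reduction and benzylic oxidation must leave the C2–O1 bond closed, which the silyl cap on the ring C oxygen secures.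

**14 to 12 through 13.** The O1–C2 bond is cut. Ring B and the C2 stereocentre disappear, leaving an open chain with a single stereocentre that has no acidic hydrogen and no heteroatom. The forward step must oxidise ring C only, close before 13 tautomerises, give the trans isomer, and stop before 14 is oxidised further.

**12 to 11 and 10.** Two O–benzyl bonds are put back and the primary alcohol carbon is returned to a carboxylic acid. The phenols must be masked before this point, and the acid is the group that binds the hydrogenation catalyst. Forward, the reducing agent must take the acid and leave the ester, and one hydrogenolysis must free both phenols.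

**10 to 9.** The two C–H bonds at the stereocentre and its benzylic neighbour are removed to give an alkene. The stereocentre becomes a trigonal carbon, so the stereochemical problem is reduced to catalytic face selection. This demands a single alkene isomer of 9 and a catalyst that accepts an alpha-aryl acrylic acid with an ortho substituent.

**9 to 6 and 8.** The C=C bond is cut. The three-carbon chain splits into a two-carbon acid on ring A and a one-carbon aldehyde on ring C. The forward condensation must give the isomer with the aryl groups cis, and both phenols must be ethers to survive it.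

**8 to 7.** The O–benzyl bond is cut, which leads to a commodity aldehyde.

**6 to 4 (through 5), 3, 2 and 1.** The acid carbon is traced to an allyl group by adding back the terminal alkene carbon. The O–benzyl bond is then cut. The bond between ring A and the allyl group is moved back to oxygen (retro-Claisen), and finally the O–allyl bond is cut. The forward rearrangement can only go to the one free ortho position, and the alkene cleavage must spare the benzyl ether and the arene.

## Other disconnections considered

**Alternative 1:** The cut removes C2–C3 and O1–C2 together. It leaves a ring A ortho-quinone methide A4, released from sulfone A2, and the ring C benzylic sulfonium salt A3 of a C2-symmetric thiolane.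
- **Forward step:** Cs2CO3 would expel sulfinate from A2 and deprotonate A3 to the ylide A5. The ylide carbon would add to the methide carbon of A4 (C2–C3), and the phenoxide would then displace the sulfide (O1–C2) to give A1.
- **In favour:** one convergent step would make a C–C bond, the ring and both stereocentres. No phenol is oxidised. The C5 bromide of A1 is a handle for the styryl arm.
- **Against:** the absolute configuration would rest wholly on a stoichiometric chiral sulfide acting on a transient, acyclic A4 with a doubly ortho-substituted benzyl ylide. A4 has hydrogens next to the methide carbon and can tautomerise to a vinylphenol. A2 and A3 each need several steps.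
- **Comparison:** on convergence and on the number of stereocentres set per step the alternative is the better plan. On trans control the two are equal, since anti closure of the betaine and anti closure of 13 both favour trans. On mechanism the alternative avoids the over-oxidation risk of step 10. Its enantiocontrol is less secure than a catalytic hydrogenation of 9 followed by substrate relay. On step economy the two come out about equal once A2, A3 and the conversion of the bromide into the stilbene are counted.

**Alternative 2:** The cut opens ring D at two C–C bonds. It leads back to the Weinreb cinnamamide A7 of a protected core and to acetylacetone A8.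
- **Forward step:** the dianion of A8 (LiN(i-Pr)2) would be acylated by A7 to the triketone A9. Aqueous KOH in the same flask would close the terminal methyl carbon onto the cinnamoyl carbonyl, with loss of water and enolisation, to give A6.
- **In favour:** ring D would arrive unprotected from a commodity diketone, so steps 14 to 16 would vanish. The alkene geometry would come from a stabilised olefination.
- **Against:** this is an endgame only. The core with both stereocentres is still needed, for instance from an aldehyde like 17 with other protecting groups. The dianion may add in the conjugate sense. A9 can close through oxygen to a pyranone. The methoxymethyl ethers of A6 would have to be removed with acid from a product that holds an acid-sensitive 4-hydroxybenzylic ether and a stilbene.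
- **Comparison:** on structure the two plans are equal at the core. On total step count the alternative is the better by about two steps. Its linear sequence is one step longer, and its last step is harsher than the buffered fluoride of step 18. On mechanism the olefination of step 17 is the more predictable C–C bond formation.

**Alternative 3:** The cut is C3–C3a. A10 is traced to the flavanone A11, in which the ring A carbon is still bonded to the carbonyl carbon.
- **Forward step:** PhI(OAc)2 and H2SO4 in trimethyl orthoformate would convert A11 into its enol ether A12 and place trivalent iodine on C3. The ring A carbon would then migrate from C4 to C3 as iodobenzene leaves, and C4 would end as the methyl ester of A10.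
- **In favour:** A11 is only a few steps from simple aromatic ketone and aldehyde precursors. The ring contraction delivers the trans product as a rule. The C3 ester is one reduction from the hydroxymethyl group, and the bromide serves as a coupling handle.
- **Against:** A11 is needed as a single enantiomer, and a 2-arylchromanone with an electron-rich aryl group can racemise by reversible ring opening under the strongly acidic conditions of the step itself. The electron-rich ring C can migrate instead of ring A, or the substrate can be dehydrogenated. The ester and the aryl acetate must be told apart afterwards.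
- **Comparison:** the stereochemical relay runs from C2 to C3, the reverse of the chosen plan, and on relative (trans) control the two are equal. On the number of steps to the dihydrobenzofuran core the alternative is the better. On absolute control the chosen plan is safer, because the stereocentre of 12 is not labile and that of A11 is. After the core, both plans need a comparable number of steps to attach ring D.

Key step: step 10

**Remarks on the chemistry**

- **Check of the structures:** CIP analysis gives (S) for 10 to 13 and (2R,3S) for 14 to 17, 22 and 23. The carbon that becomes C3 keeps the same spatial arrangement from 10 to 23, so no structure needed correction.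
- **Design change before the key step:** both phenols are carried as benzyl ethers from 4 and 8 to 11. A free or acylated ortho-hydroxyphenylacetic acid would close to a benzofuran-2-one, and Ac2O would acylate free phenols in step 6. One hydrogenolysis then frees both phenols of 12.
- **Assumption:** the enantiomer of the chiral spiro phosphine-oxazoline ligand L (SpinPHOX type) in step 7 is chosen so that (S)-10 results. Both enantiomers of the ligand are accessible.

## Route

**Step 1**
Reactants: 1 methyl vanillate
Product: 2 methyl 3-methoxy-4-(prop-2-en-1-yloxy)benzoate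
Conditions: allyl bromide, K2CO3, acetone, reflux
Reagents that add atoms: allyl bromide, C=CCBr
Why: Williamson O-alkylation of the phenoxide by an allylic bromide (SN2); the methyl ester is inert to K2CO3 in acetone.

**Step 2**
Reactants: 2 methyl 3-methoxy-4-(prop-2-en-1-yloxy)benzoate
Product: 3 methyl 4-hydroxy-3-methoxy-5-(prop-2-en-1-yl)benzoate
Conditions: neat, 200 °C, Ar
Reagents that add atoms: none
Why: Aromatic Claisen rearrangement ([3,3] shift, then tautomerisation); one ortho position carries the methoxy group, so the allyl group can only arrive at the free ortho carbon, the future C3a.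

**Step 3**
Reactants: 3 methyl 4-hydroxy-3-methoxy-5-(prop-2-en-1-yl)benzoate
Product: 4 methyl 4-(benzyloxy)-3-methoxy-5-(prop-2-en-1-yl)benzoate
Conditions: BnBr, K2CO3, DMF, 60 °C
Reagents that add atoms: benzyl bromide, BrCc1ccccc1
Why: Williamson benzylation; the benzyl ether prevents lactonisation onto the acetic acid chain in steps 4 and 6 and should survive ozone at low conversion time, Ac2O/Et3N, the iridium hydrogenation and borane.

**Step 4**
Reactants: 4 methyl 4-(benzyloxy)-3-methoxy-5-(prop-2-en-1-yl)benzoate
Product: 6 2-[2-(benzyloxy)-3-methoxy-5-(methoxycarbonyl)phenyl]acetic acid, via arylacetaldehyde 5 (not isolated)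
Conditions: O3, MeCN/H2O (9:1), 0 °C; then aq. NaClO2, 0 °C → rt; acidic work-up
Reagents that add atoms: ozone, [O-][O+]=O; sodium chlorite, [Na+].[O-]Cl=O
Why: Ozonolysis in aqueous MeCN hydrolyses the carbonyl oxide directly to the aldehyde, and chlorite added to the same flask performs a Pinnick-type oxidation with the H2O2 from the first stage as hypochlorite scavenger; the terminal alkene should react with ozone far faster than the arene rings or the benzyl ether.

**Step 5**
Reactants: 7 syringaldehyde
Product: 8 4-(benzyloxy)-3,5-dimethoxybenzaldehyde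
Conditions: BnBr, K2CO3, DMF, 60 °C
Reagents that add atoms: benzyl bromide, BrCc1ccccc1
Why: Williamson benzylation of the acidic, hindered syringyl phenol; the aldehyde takes no part.

**Step 6**
Reactants: 6 2-[2-(benzyloxy)-3-methoxy-5-(methoxycarbonyl)phenyl]acetic acid; 8 4-(benzyloxy)-3,5-dimethoxybenzaldehyde
Product: 9 (2E)-2-[2-(benzyloxy)-3-methoxy-5-(methoxycarbonyl)phenyl]-3-[4-(benzyloxy)-3,5-dimethoxyphenyl]prop-2-enoic acid (aryl groups cis)
Conditions: Ac2O, Et3N, 110 °C; aq. HCl work-up; recrystallisation
Reagents that add atoms: none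
Why: Perkin condensation (arylacetic acid variant): the mixed anhydride of 6 is enolised by Et3N, adds to 8 and loses acetate, which should give the acid with the two aryl groups cis as the favoured isomer; crystallisation should secure a single alkene isomer for step 7.

**Step 7**
Reactants: 9 (2E)-2-[2-(benzyloxy)-3-methoxy-5-(methoxycarbonyl)phenyl]-3-[4-(benzyloxy)-3,5-dimethoxyphenyl]prop-2-enoic acid
Product: 10 (2S)-2-[2-(benzyloxy)-3-methoxy-5-(methoxycarbonyl)phenyl]-3-[4-(benzyloxy)-3,5-dimethoxyphenyl]propanoic acid
Conditions: H2 (10 bar), [Ir(cod)(L)][B(C6H3(CF3)2)4] (1 mol %), Et3N, MeOH, rt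
Reagents that add atoms: none
Why: Asymmetric hydrogenation of an alpha-aryl cinnamic acid by a cationic complex of monovalent iridium with a chiral P,N ligand; the carboxylate binds the metal and the ligand selects the alkene face, which sets the future C3 as S. Benzyl ethers and the methyl ester are inert to this homogeneous catalyst.

**Step 8**
Reactants: 10 (2S)-2-[2-(benzyloxy)-3-methoxy-5-(methoxycarbonyl)phenyl]-3-[4-(benzyloxy)-3,5-dimethoxyphenyl]propanoic acid
Product: 11 methyl 4-(benzyloxy)-3-[(2S)-1-[4-(benzyloxy)-3,5-dimethoxyphenyl]-3-hydroxypropan-2-yl]-5-methoxybenzoate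
Conditions: BH3·THF, THF, 0 °C → rt; MeOH quench
Reagents that add atoms: none
Why: Borane reduces a carboxylic acid through its acyloxyborane much faster than an aromatic methyl ester, so only the acid should become the primary alcohol; the stereocentre is not enolised under these non-basic conditions.

**Step 9**
Reactants: 11 methyl 4-(benzyloxy)-3-[(2S)-1-[4-(benzyloxy)-3,5-dimethoxyphenyl]-3-hydroxypropan-2-yl]-5-methoxybenzoate
Product: 12 methyl 4-hydroxy-3-[(2S)-1-hydroxy-3-(4-hydroxy-3,5-dimethoxyphenyl)propan-2-yl]-5-methoxybenzoate
Conditions: H2 (1 atm), Pd/C, EtOAc/MeOH, rt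
Reagents that add atoms: none
Why: Hydrogenolysis of both O-benzyl ethers over Pd/C should free the two phenols in one operation; the molecule holds no alkene, halide or other benzylic C–O bond.

**Step 10**
Reactants: 12 methyl 4-hydroxy-3-[(2S)-1-hydroxy-3-(4-hydroxy-3,5-dimethoxyphenyl)propan-2-yl]-5-methoxybenzoate
Product: 14 methyl (2R,3S)-2-(4-hydroxy-3,5-dimethoxyphenyl)-3-(hydroxymethyl)-7-methoxy-2,3-dihydro-1-benzofuran-5-carboxylate, via para-quinone methide 13 (not isolated)
Conditions: Ag2O (1.05 equiv), CH2Cl2, rt, dark; filtration through Celite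
Reagents that add atoms: none
Why: Ag2O should take two electrons and two protons from the ring C phenol and its para benzylic CH2 (phenoxyl radical, then loss of the benzylic hydrogen) to give the para-quinone methide 13, and the C7a phenol then adds to the methide carbon in an oxa-1,6-addition that restores the aromaticity of ring C and forms O1–C2. The closest known reaction type is the Ag2O or DDQ oxidation of 4-alkyl-2,6-dimethoxyphenols to para-quinone methides with capture by an internal oxygen nucleophile, and the same methide is the intermediate that closes phenylcoumarans in oxidative phenol coupling. Ring B closes in the 5-exo-trig mode, since the methide C=C lies outside the new ring; closure by the primary alcohol would be a four-membered ring and should not compete. The new stereocentre C2 is controlled by C3: in the envelope transition state the quinoid ring takes the position anti to the CH2OH group, which gives the trans (2R,3S) isomer, and because the closure can reverse through the methide the trans isomer is also the thermodynamic one. The step needs chemoselective oxidation, which the substrate secures because ring C has two methoxy donors and a para alkyl group whereas the ring A phenol is deactivated by the para ester. It also needs closure to outrun tautomerisation of 13 to a styrene, which the five-atom tether and the nucleophilic phenol should ensure. One equivalent of oxidant and prompt filtration are used so that 14, which still carries the ring C phenol, is not oxidised on to the benzofuran.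

**Step 11**
Reactants: 14 methyl (2R,3S)-2-(4-hydroxy-3,5-dimethoxyphenyl)-3-(hydroxymethyl)-7-methoxy-2,3-dihydro-1-benzofuran-5-carboxylate
Product: 15 methyl (2R,3S)-2-[4-(tert-butyldimethylsilyloxy)-3,5-dimethoxyphenyl]-3-[(tert-butyldimethylsilyloxy)methyl]-7-methoxy-2,3-dihydro-1-benzofuran-5-carboxylate
Conditions: TBSCl (3 equiv), imidazole, DMF, rt → 40 °C
Reagents that add atoms: tert-butyldimethylsilyl chloride, CC(C)(C)[Si](C)(C)Cl
Why: Imidazole-promoted silylation of the ring C phenol and the primary alcohol; capping the phenol closes the path back to the quinone methide, so the C2–O1 bond is locked for the following steps.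

**Step 12**
Reactants: 15 methyl (2R,3S)-2-[4-(tert-butyldimethylsilyloxy)-3,5-dimethoxyphenyl]-3-[(tert-butyldimethylsilyloxy)methyl]-7-methoxy-2,3-dihydro-1-benzofuran-5-carboxylate
Product: 16 [(2R,3S)-2-[4-(tert-butyldimethylsilyloxy)-3,5-dimethoxyphenyl]-3-[(tert-butyldimethylsilyloxy)methyl]-7-methoxy-2,3-dihydro-1-benzofuran-5-yl]methanol
Conditions: i-Bu2AlH (2.5 equiv), CH2Cl2, −78 → 0 °C; aq. potassium sodium tartrate
Reagents that add atoms: none
Why: Hydride reduction of the aryl ester to the benzylic alcohol; silyl ethers, aryl ethers and both stereocentres are not affected at low temperature.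

**Step 13**
Reactants: 16 [(2R,3S)-2-[4-(tert-butyldimethylsilyloxy)-3,5-dimethoxyphenyl]-3-[(tert-butyldimethylsilyloxy)methyl]-7-methoxy-2,3-dihydro-1-benzofuran-5-yl]methanol
Product: 17 (2R,3S)-2-[4-(tert-butyldimethylsilyloxy)-3,5-dimethoxyphenyl]-3-[(tert-butyldimethylsilyloxy)methyl]-7-methoxy-2,3-dihydro-1-benzofuran-5-carbaldehyde
Conditions: MnO2 (excess), CH2Cl2, rt
Reagents that add atoms: none
Why: MnO2 oxidises benzylic alcohols to aldehydes selectively and stops there; no other free hydroxyl is present.

**Step 14**
Reactants: 18 3,5-dihydroxybenzyl alcohol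
Product: 19 1,3-bis(tert-butyldimethylsilyloxy)-5-[(tert-butyldimethylsilyloxy)methyl]benzene
Conditions: TBSCl (3.5 equiv), imidazole, DMF, rt
Reagents that add atoms: tert-butyldimethylsilyl chloride, CC(C)(C)[Si](C)(C)Cl
Why: Exhaustive imidazole-promoted silylation; no selectivity between the three hydroxyls is required.

**Step 15**
Reactants: 19 1,3-bis(tert-butyldimethylsilyloxy)-5-[(tert-butyldimethylsilyloxy)methyl]benzene
Product: 20 1-(bromomethyl)-3,5-bis(tert-butyldimethylsilyloxy)benzene
Conditions: Ph3PBr2 (1.1 equiv), CH2Cl2, 0 °C → rt
Reagents that add atoms: dibromotriphenylphosphorane, BrP(Br)(c1ccccc1)(c1ccccc1)c1ccccc1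
Why: Direct conversion of an alkyl silyl ether into a bromide: the ether oxygen attacks phosphorus, the silyl group leaves as its bromide, and bromide displaces triphenylphosphine oxide at the benzylic carbon (SN2); aryl silyl ethers cannot undergo this displacement and should remain.

**Step 16**
Reactants: 20 1-(bromomethyl)-3,5-bis(tert-butyldimethylsilyloxy)benzene
Product: 21 diethyl {[3,5-bis(tert-butyldimethylsilyloxy)phenyl]methyl}phosphonate
Conditions: P(OEt)3, neat, 130 °C
Reagents that add atoms: triethyl phosphite, CCOP(OCC)OCC
Why: Michaelis–Arbuzov reaction: SN2 attack of phosphorus on the benzylic bromide, then dealkylation of the phosphonium salt by bromide.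

**Step 17**
Reactants: 17 (2R,3S)-2-[4-(tert-butyldimethylsilyloxy)-3,5-dimethoxyphenyl]-3-[(tert-butyldimethylsilyloxy)methyl]-7-methoxy-2,3-dihydro-1-benzofuran-5-carbaldehyde; 21 diethyl {[3,5-bis(tert-butyldimethylsilyloxy)phenyl]methyl}phosphonate
Product: 22 (2R,3S)-5-[(E)-2-[3,5-bis(tert-butyldimethylsilyloxy)phenyl]ethenyl]-2-[4-(tert-butyldimethylsilyloxy)-3,5-dimethoxyphenyl]-3-[(tert-butyldimethylsilyloxy)methyl]-7-methoxy-2,3-dihydro-1-benzofuran
Conditions: 21, NaH, THF, 0 °C; then 17, 0 °C → rt
Reagents that add atoms: none
Why: Horner–Wadsworth–Emmons olefination of a non-enolisable aryl aldehyde with a benzylic phosphonate anion; reversible addition and elimination through the less crowded oxaphosphetane should give the (E)-stilbene. C2 and C3 carry no hydrogen acidic enough to be touched.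

**Step 18**
Reactants: 22 (2R,3S)-5-[(E)-2-[3,5-bis(tert-butyldimethylsilyloxy)phenyl]ethenyl]-2-[4-(tert-butyldimethylsilyloxy)-3,5-dimethoxyphenyl]-3-[(tert-butyldimethylsilyloxy)methyl]-7-methoxy-2,3-dihydro-1-benzofuran
Product: 23 gnetucleistol F
Conditions: Bu4NF (5 equiv), AcOH (5 equiv), THF, 0 °C → rt, dark
Reagents that add atoms: none
Why: Fluoride cleaves all four Si–O bonds; acetic acid keeps the ring C phenol protonated so that it cannot open the C2–O1 bond through the quinone methide, and light is excluded to keep the stilbene E.

## Compound list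

1 | methyl vanillate (methyl 4-hydroxy-3-methoxybenzoate) | COc1cc(C(=O)OC)ccc1O | starting material
2 | methyl 3-methoxy-4-(prop-2-en-1-yloxy)benzoate | COc1cc(C(=O)OC)ccc1OCC=C | intermediate
3 | methyl 4-hydroxy-3-methoxy-5-(prop-2-en-1-yl)benzoate | COc1cc(C(=O)OC)cc(CC=C)c1O | intermediate
4 | methyl 4-(benzyloxy)-3-methoxy-5-(prop-2-en-1-yl)benzoate | COc1cc(C(=O)OC)cc(CC=C)c1OCc1ccccc1 | intermediate
5 | methyl 4-(benzyloxy)-3-methoxy-5-(2-oxoethyl)benzoate | COc1cc(C(=O)OC)cc(CC=O)c1OCc1ccccc1 | intermediate (not isolated)
6 | 2-[2-(benzyloxy)-3-methoxy-5-(methoxycarbonyl)phenyl]acetic acid | COc1cc(C(=O)OC)cc(CC(=O)O)c1OCc1ccccc1 | intermediate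
7 | syringaldehyde (4-hydroxy-3,5-dimethoxybenzaldehyde) | COc1cc(C=O)cc(OC)c1O | starting material
8 | 4-(benzyloxy)-3,5-dimethoxybenzaldehyde | COc1cc(C=O)cc(OC)c1OCc1ccccc1 | intermediate
9 | (2E)-2-[2-(benzyloxy)-3-methoxy-5-(methoxycarbonyl)phenyl]-3-[4-(benzyloxy)-3,5-dimethoxyphenyl]prop-2-enoic acid | OC(=O)/C(=C/c1cc(OC)c(OCc2ccccc2)c(OC)c1)c1cc(C(=O)OC)cc(OC)c1OCc1ccccc1 | intermediate
10 | (2S)-2-[2-(benzyloxy)-3-methoxy-5-(methoxycarbonyl)phenyl]-3-[4-(benzyloxy)-3,5-dimethoxyphenyl]propanoic acid | COc1cc(C[C@H](C(=O)O)c2cc(C(=O)OC)cc(OC)c2OCc2ccccc2)cc(OC)c1OCc1ccccc1 | intermediate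
11 | methyl 4-(benzyloxy)-3-[(2S)-1-[4-(benzyloxy)-3,5-dimethoxyphenyl]-3-hydroxypropan-2-yl]-5-methoxybenzoate | COc1cc(C[C@H](CO)c2cc(C(=O)OC)cc(OC)c2OCc2ccccc2)cc(OC)c1OCc1ccccc1 | intermediate
12 | methyl 4-hydroxy-3-[(2S)-1-hydroxy-3-(4-hydroxy-3,5-dimethoxyphenyl)propan-2-yl]-5-methoxybenzoate | COc1cc(C[C@H](CO)c2cc(C(=O)OC)cc(OC)c2O)cc(OC)c1O | intermediate
13 | methyl 3-[(2S)-1-(3,5-dimethoxy-4-oxocyclohexa-2,5-dien-1-ylidene)-3-hydroxypropan-2-yl]-4-hydroxy-5-methoxybenzoate | COC1=CC(=C[C@H](CO)c2cc(C(=O)OC)cc(OC)c2O)C=C(OC)C1=O | intermediate (not isolated)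
14 | methyl (2R,3S)-2-(4-hydroxy-3,5-dimethoxyphenyl)-3-(hydroxymethyl)-7-methoxy-2,3-dihydro-1-benzofuran-5-carboxylate | COc1cc([C@@H]2Oc3c(OC)cc(C(=O)OC)cc3[C@H]2CO)cc(OC)c1O | intermediate
15 | methyl (2R,3S)-2-[4-(tert-butyldimethylsilyloxy)-3,5-dimethoxyphenyl]-3-[(tert-butyldimethylsilyloxy)methyl]-7-methoxy-2,3-dihydro-1-benzofuran-5-carboxylate | COc1cc([C@@H]2Oc3c(OC)cc(C(=O)OC)cc3[C@H]2CO[Si](C)(C)C(C)(C)C)cc(OC)c1O[Si](C)(C)C(C)(C)C | intermediate
16 | [(2R,3S)-2-[4-(tert-butyldimethylsilyloxy)-3,5-dimethoxyphenyl]-3-[(tert-butyldimethylsilyloxy)methyl]-7-methoxy-2,3-dihydro-1-benzofuran-5-yl]methanol | COc1cc([C@@H]2Oc3c(OC)cc(CO)cc3[C@H]2CO[Si](C)(C)C(C)(C)C)cc(OC)c1O[Si](C)(C)C(C)(C)C | intermediate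
17 | (2R,3S)-2-[4-(tert-butyldimethylsilyloxy)-3,5-dimethoxyphenyl]-3-[(tert-butyldimethylsilyloxy)methyl]-7-methoxy-2,3-dihydro-1-benzofuran-5-carbaldehyde | COc1cc([C@@H]2Oc3c(OC)cc(C=O)cc3[C@H]2CO[Si](C)(C)C(C)(C)C)cc(OC)c1O[Si](C)(C)C(C)(C)C | intermediate
18 | 3,5-dihydroxybenzyl alcohol (5-(hydroxymethyl)benzene-1,3-diol) | OCc1cc(O)cc(O)c1 | starting material
19 | 1,3-bis(tert-butyldimethylsilyloxy)-5-[(tert-butyldimethylsilyloxy)methyl]benzene | CC(C)(C)[Si](C)(C)OCc1cc(O[Si](C)(C)C(C)(C)C)cc(O[Si](C)(C)C(C)(C)C)c1 | intermediate
20 | 1-(bromomethyl)-3,5-bis(tert-butyldimethylsilyloxy)benzene | BrCc1cc(O[Si](C)(C)C(C)(C)C)cc(O[Si](C)(C)C(C)(C)C)c1 | intermediate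
21 | diethyl {[3,5-bis(tert-butyldimethylsilyloxy)phenyl]methyl}phosphonate | CCOP(=O)(Cc1cc(O[Si](C)(C)C(C)(C)C)cc(O[Si](C)(C)C(C)(C)C)c1)OCC | intermediate
22 | (2R,3S)-5-[(E)-2-[3,5-bis(tert-butyldimethylsilyloxy)phenyl]ethenyl]-2-[4-(tert-butyldimethylsilyloxy)-3,5-dimethoxyphenyl]-3-[(tert-butyldimethylsilyloxy)methyl]-7-methoxy-2,3-dihydro-1-benzofuran | COc1cc([C@@H]2Oc3c(OC)cc(/C=C/c4cc(O[Si](C)(C)C(C)(C)C)cc(O[Si](C)(C)C(C)(C)C)c4)cc3[C@H]2CO[Si](C)(C)C(C)(C)C)cc(OC)c1O[Si](C)(C)C(C)(C)C | intermediate
23 | gnetucleistol F, 5-[(E)-2-[(2R,3S)-2-(4-hydroxy-3,5-dimethoxyphenyl)-3-(hydroxymethyl)-7-methoxy-2,3-dihydro-1-benzofuran-5-yl]ethenyl]benzene-1,3-diol | COc1cc([C@@H]2Oc3c(OC)cc(/C=C/c4cc(O)cc(O)c4)cc3[C@H]2CO)cc(OC)c1O | target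

## Step count and least certain steps

Total step count: 18. Longest linear sequence: 14 steps (steps 1 to 4, 6 to 13, 17 and 18). Step 5 and steps 14 to 16 are side branches.

**Step 10 (key step).**
- **Risk:** the methide 13 may tautomerise to a styrene before the ring closes, which would erase the C3 stereocentre. The product may also be oxidised a second time towards the benzofuran, because 14 still carries the oxidisable ring C phenol and a benzylic hydrogen at C2.
- **Fallback:** it sets out from 12 and returns at 14, and it separates the oxidation from the ring closure. 12 would be oxidised with DDQ (1 equiv) in CH2Cl2/MeOH at 0 °C, so that the methide is intercepted at once by the solvent. This would give methyl 4-hydroxy-3-[(2S)-1-hydroxy-3-(4-hydroxy-3,5-dimethoxyphenyl)-3-methoxypropan-2-yl]-5-methoxybenzoate F1, as both epimers at the methoxy-bearing carbon, possibly together with some 14. Catalytic camphorsulfonic acid in CH2Cl2 at 0 °C would then ionise the benzylic ether of F1 and close ring B with loss of methanol. Under these equilibrating conditions the material should converge on trans 14.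

**Step 7.**
- **Risk:** slow hydrogenation or poor facial selectivity, because the ortho benzyloxy group twists the alpha-aryl ring out of the alkene plane and crowds the site where the carboxylate binds iridium.
- **Fallback:** it sets out from 6 and 8 and returns at 10. It replaces catalytic face selection by auxiliary-controlled alkylation and also bypasses step 6.
  - 6 would be coupled with (4S)-4-benzyl-1,3-oxazolidin-2-one (DCC, DMAP, CH2Cl2) to give methyl 3-{2-[(4S)-4-benzyl-2-oxo-1,3-oxazolidin-3-yl]-2-oxoethyl}-4-(benzyloxy)-5-methoxybenzoate F2.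
  - 8 would be reduced (NaBH4, MeOH) to [4-(benzyloxy)-3,5-dimethoxyphenyl]methanol F3 and converted with PBr3 (CH2Cl2, 0 °C) into 2-(benzyloxy)-5-(bromomethyl)-1,3-dimethoxybenzene F4.
  - The sodium enolate of F2 (NaN(SiMe3)2, THF, −78 °C) would be alkylated by F4 on the face away from the auxiliary benzyl group. This would give methyl 3-[(2S)-1-[(4S)-4-benzyl-2-oxo-1,3-oxazolidin-3-yl]-3-[4-(benzyloxy)-3,5-dimethoxyphenyl]-1-oxopropan-2-yl]-4-(benzyloxy)-5-methoxybenzoate F5.
  - LiOH/H2O2 (THF/H2O, 0 °C) would then release 10 and the auxiliary.

**Step 4.**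
- **Risk:** ozone may attack the dialkoxy arene or the benzylic ether once the alkene is consumed, and the arylacetaldehyde may self-condense before it is oxidised.
- **Fallback:** it sets out from 4 and returns at 6, and it avoids ozone. 4 would be dihydroxylated (K2OsO2(OH)4 cat., N-methylmorpholine N-oxide, acetone/H2O) to methyl 4-(benzyloxy)-3-(2,3-dihydroxypropyl)-5-methoxybenzoate F6. The diol would be cleaved with NaIO4 (THF/H2O) to 5, here isolated crude, and 5 oxidised with NaClO2, NaH2PO4 and 2-methylbut-2-ene (t-BuOH/H2O) to 6.

**Step 15.**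
- **Risk:** loss of the aryl silyl groups through the acid and bromide formed, or incomplete exchange at the benzylic position.
- **Fallback:** it sets out from 19 and returns at 20, through a free alcohol. Pyridinium p-toluenesulfonate in EtOH would remove the benzylic silyl ether selectively, since alkyl silyl ethers solvolyse faster than aryl ones under mild acid. This would give [3,5-bis(tert-butyldimethylsilyloxy)phenyl]methanol F7, which CBr4/PPh3 (CH2Cl2, 0 °C) would convert into 20.

## Further compounds

F1 | step 10 | methyl 4-hydroxy-3-[(2S)-1-hydroxy-3-(4-hydroxy-3,5-dimethoxyphenyl)-3-methoxypropan-2-yl]-5-methoxybenzoate (both epimers at the methoxy-bearing carbon) | COc1cc(C(OC)[C@H](CO)c2cc(C(=O)OC)cc(OC)c2O)cc(OC)c1O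
F2 | step 7 | methyl 3-{2-[(4S)-4-benzyl-2-oxo-1,3-oxazolidin-3-yl]-2-oxoethyl}-4-(benzyloxy)-5-methoxybenzoate | COc1cc(C(=O)OC)cc(CC(=O)N2[C@@H](Cc3ccccc3)COC2=O)c1OCc1ccccc1
F3 | step 7 | [4-(benzyloxy)-3,5-dimethoxyphenyl]methanol | COc1cc(CO)cc(OC)c1OCc1ccccc1
F4 | step 7 | 2-(benzyloxy)-5-(bromomethyl)-1,3-dimethoxybenzene | COc1cc(CBr)cc(OC)c1OCc1ccccc1
F5 | step 7 | methyl 3-[(2S)-1-[(4S)-4-benzyl-2-oxo-1,3-oxazolidin-3-yl]-3-[4-(benzyloxy)-3,5-dimethoxyphenyl]-1-oxopropan-2-yl]-4-(benzyloxy)-5-methoxybenzoate | COc1cc(C[C@H](C(=O)N2[C@@H](Cc3ccccc3)COC2=O)c2cc(C(=O)OC)cc(OC)c2OCc2ccccc2)cc(OC)c1OCc1ccccc1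
F6 | step 4 | methyl 4-(benzyloxy)-3-(2,3-dihydroxypropyl)-5-methoxybenzoate (racemic) | COc1cc(C(=O)OC)cc(CC(O)CO)c1OCc1ccccc1
F7 | step 15 | [3,5-bis(tert-butyldimethylsilyloxy)phenyl]methanol | OCc1cc(O[Si](C)(C)C(C)(C)C)cc(O[Si](C)(C)C(C)(C)C)c1
A1 | alternative 1 | (2R,3S)-5-bromo-3-(tert-butyldimethylsilyloxymethyl)-2-(3,5-dimethoxy-4-triisopropylsilyloxyphenyl)-7-methoxy-2,3-dihydrobenzofuran | COc1cc([C@@H]2Oc3c(OC)cc(Br)cc3[C@H]2CO[Si](C)(C)C(C)(C)C)cc(OC)c1O[Si](C(C)C)(C(C)C)C(C)C
A2 | alternative 1 | 4-bromo-2-[2-(tert-butyldimethylsilyloxy)-1-(4-methylphenylsulfonyl)ethyl]-6-methoxyphenol (racemic) | COc1cc(Br)cc(C(CO[Si](C)(C)C(C)(C)C)S(=O)(=O)c2ccc(C)cc2)c1O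
A3 | alternative 1 | (2R,5R)-1-[3,5-dimethoxy-4-(triisopropylsilyloxy)benzyl]-2,5-dimethylthiolan-1-ium trifluoromethanesulfonate | C[C@@H]1CC[C@@H](C)[S+]1Cc1cc(OC)c(O[Si](C(C)C)(C(C)C)C(C)C)c(OC)c1.[O-]S(=O)(=O)C(F)(F)F
A4 | alternative 1 | 4-bromo-6-[2-(tert-butyldimethylsilyloxy)ethylidene]-2-methoxycyclohexa-2,4-dien-1-one | COC1=CC(Br)=CC(=CCO[Si](C)(C)C(C)(C)C)C1=O
A5 | alternative 1 | [(2R,5R)-2,5-dimethylthiolan-1-ium-1-yl][3,5-dimethoxy-4-(triisopropylsilyloxy)phenyl]methanide | C[C@@H]1CC[C@@H](C)[S+]1[CH-]c1cc(OC)c(O[Si](C(C)C)(C(C)C)C(C)C)c(OC)c1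
A6 | alternative 2 | gnetucleistol F bis(methoxymethyl) ether, 5-[(E)-2-[(2R,3S)-2-[3,5-dimethoxy-4-(methoxymethoxy)phenyl]-7-methoxy-3-[(methoxymethoxy)methyl]-2,3-dihydro-1-benzofuran-5-yl]ethenyl]benzene-1,3-diol | COCOc1c(OC)cc([C@@H]2Oc3c(OC)cc(/C=C/c4cc(O)cc(O)c4)cc3[C@H]2COCOC)cc1OC
A7 | alternative 2 | (2E)-3-[(2R,3S)-2-[3,5-dimethoxy-4-(methoxymethoxy)phenyl]-7-methoxy-3-[(methoxymethoxy)methyl]-2,3-dihydro-1-benzofuran-5-yl]-N-methoxy-N-methylprop-2-enamide | COCOc1c(OC)cc([C@@H]2Oc3c(OC)cc(/C=C/C(=O)N(C)OC)cc3[C@H]2COCOC)cc1OC
A8 | alternative 2 | acetylacetone (pentane-2,4-dione) | CC(=O)CC(C)=O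
A9 | alternative 2 | (1E)-1-[(2R,3S)-2-[3,5-dimethoxy-4-(methoxymethoxy)phenyl]-7-methoxy-3-[(methoxymethoxy)methyl]-2,3-dihydro-1-benzofuran-5-yl]oct-1-ene-3,5,7-trione | COCOc1c(OC)cc([C@@H]2Oc3c(OC)cc(/C=C/C(=O)CC(=O)CC(C)=O)cc3[C@H]2COCOC)cc1OC
A10 | alternative 3 | methyl (2R,3R)-2-(4-acetoxy-3,5-dimethoxyphenyl)-5-bromo-7-methoxy-2,3-dihydrobenzofuran-3-carboxylate (trans) | COc1cc([C@@H]2Oc3c(OC)cc(Br)cc3[C@H]2C(=O)OC)cc(OC)c1OC(C)=O
A11 | alternative 3 | 4-[(2R)-6-bromo-8-methoxy-4-oxo-3,4-dihydro-2H-chromen-2-yl]-2,6-dimethoxyphenyl acetate | COc1cc([C@@H]2Oc3c(OC)cc(Br)cc3C(=O)C2)cc(OC)c1OC(C)=O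
A12 | alternative 3 | 4-[(2R)-6-bromo-4,8-dimethoxy-2H-chromen-2-yl]-2,6-dimethoxyphenyl acetate | COc1cc([C@@H]2Oc3c(OC)cc(Br)cc3C(OC)=C2)cc(OC)c1OC(C)=O
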